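(Readings and results come from a simulation from invented constants, noise included.)

| flask | substrate | other conformer | remark | time |
|---|---|---|---|---|
| autumn | 0.20 M | 0.034 equiv | run made earlier |  |
| dusk | 0.20 M | 1.2 equiv | run made earlier |  |
| alder | 0.20 M | 0.0300 equiv |  | 40 min |
| elm | 0.20 M | 0.0800 equiv |  | 40 min |
| maple | 0.20 M | 0.250 equiv |  | 40 min |
| birch | 0.20 M | 0.800 equiv |  | 40 min |

- autumn (time / min: target / %, substrate / %): 2.50: 3.3, 88.3; 8.00: 10.8, 73.2; 12.0: 13.7, 63.1; 20.0: 16.9, 48.8
- dusk (time / min: target / %, substrate / %): 5.00: 3.3, 44.0; 10.0: 6.5, 39.1; 15.0: 7.7, 33.6; 20.0: 10.3, 28.0

(standard deviation of a reading: 0.5 percentage points)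

- "hardly changes" means that all values lie within two and a half points (for a concentration: within two and a half percent of the largest)

* amount of target at the end, in percent of the substrate and other conformer together charged for alder, elm, maple, birch, in this order
* the course of these numbers from the first flask to the last (falls all the way / rises, then falls / hardly changes / falls, then rises / rises all the way)

**Charged amounts.** Every percentage here is a share of substrate and other conformer together, so added other conformer enlarges the total and shrinks the share of substrate. That share is 96.7% in autumn and 45.5% in dusk.

**Reaction time.** Autumn target gains 2.9 percentage points from 8.00 min to 12.0 min, but 3.2 points over the longer stretch to 20.0 min, so its rate sinks. By hand, the stretch to 40 min should therefore add little target.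

**Other conformer.** Read as a first-order decay, dusk substrate falls at 0.0236 /min from 5.00 min to 10.0 min, slower than the 0.0365 /min from 15.0 min to 20.0 min. Autumn reads 0.0339 /min. By hand, these readings fit a feed from other conformer into substrate that fades early in dusk.

**The worth.** Take target at 20.0 min as proportional to the substrate share plus a constant times the other-conformer share. The readings of 16.9% in autumn and 10.3% in dusk then give 0.257. This is the worth: the fraction of a substrate unit that one unit of other conformer counts for in target. As a reading, it carries the scatter. Being below one, it makes the reckoned target fall as equivalents rise at fixed substrate concentration and time, and, carried over unchanged to 40 min, this reckoning puts birch at 0.684 of alder.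

**The forecast.** It gives 21%, 20.3%, 18.3% and 14.3%, a course that falls all the way: “Because the other conformer is a poor source of target, the percentage falls steadily as its share increases”. Its birch stands at 0.681 of its alder.

**The result.** The flasks end at 19.9%, 19.1%, 16.9% and 12.5%; the course falls all the way.

    substrate ⇌ other conformer (K = 0.400, k = 0.0190 /min)
    substrate ⇌ target (K = 1.10, k = 0.0180 /min)
    other conformer → isomer of the product (k = 0.210 /min)
    substrate + target → side product (k = 0.150 /M/min)

**Worth applied.** At 40.0 min, alder makes target at 0.959 of the rate at which it uses target up, each step taken net. Birch ends at 0.628 of alder, against the 0.684 reckoned from the worth. For maple, the same worth gives 0.870 of alder, and the flask ends at 0.849.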